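About 0.0754 M of second end groups is the number we carry through this flask. It is the crossover level, the level at which a lost first end group ends as a link as often as it ends any other way, so that the selectivity factor is one.

| setting | north | south-west | flask |
|---|---|---|---|
| first end groups | 0.10 M | 0.10 M | 0.10 M |
| second end groups | 1.02 equiv | 1.02 equiv | 1.02 equiv |
| protic impurity | 0.010 M | 0.015 M | 0.0200 M |
| remark | run made earlier | run made earlier |  |
| time |  |  | 15 h |

- north (time / h: links / %, first end groups / %): 1.33: 8.2, 85.5; 2.50: 13.4, 75.1; 4.00: 19.3, 64.8; 5.00: 22.0, 58.3; 6.00: 23.9, 53.0; 8.00: 27.5, 44.7; 10.0: 29.7, 37.8
- south-west (time / h: links / %, first end groups / %): 0.667: 3.7, 92.1; 1.00: 5.9, 88.6; 1.50: 9.2, 84.0; 2.50: 13.9, 75.0; 4.00: 19.0, 64.1; 6.00: 23.9, 53.3; 10.0: 29.4, 38.2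

(standard deviation of a reading: 0.3 percentage points)

* amount of links in percent of the first end groups charged, at 1.5 h, 5.0 h and 15 h

- percentages count the first end groups that a species holds: one self-condensation product counts as two
- what may be going on: first end groups + second end groups -> links; second end groups + protic impurity -> quenched reagent; first end groups + second end groups -> rings; 2 first end groups -> self-condensation product

We read this level from the north run. Up to 2.50 h, links gained 1.17 times what went elsewhere, but from 4.00 h to 10.0 h they gained 0.627 times, so the ratio sinks as the flask thins out. We take it as the level over the crossover level. The second end groups are charged nearly equal to the first, so the first stand in for them. Over the whole run, a mean level of 0.0689 M and a ratio of 0.914 give the number above.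

The protic impurity we treat as a correction. From north to south-west it rose by 0.00500 M, and links at 10.0 h differed by 0.3 percentage points, against a scatter of 0.3 points. So we reckon from the north run and expect to land a little high.

In north, first end groups fell from 58.3% to 37.8% between 5.00 h and 10.0 h. The same factor over the next 5.00 h gives 24.5%. The mean level is then 0.0312 M, and our links at 15 h come to 33.6%.

The forecast gives 9.1%, 21.7% and 32.3%, on the ground: “Impurity therefore has little effect at these levels”.

The flask gives 9.10%, 21.5% and 33.1%.

    first end groups + second end groups → links (k = 0.710 /M/h)
    second end groups + protic impurity → quenched reagent (k = 0.260 /M/h)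
    first end groups + second end groups → rings, rate k3*[first end groups] as long as [second end groups] is above zero (k = 0.0520 /h)
    2 first end groups → self-condensation product (k = 1.40 × 10⁻⁴ /M/h)

Quenched reagent reached 0.00365 M at 15.0 h, beside the 0.10 M of first end groups charged. The flask held 0.0850 M of second end groups at 1.50 h, above the crossover level, with links at 9.10% and rings at 7.14%. At 7.50 h it held 0.0464 M, below that level. Run at twice the dilution, the flask starts with 0.0510 M of second end groups, below the crossover level from the outset, and its links come to 20.6% of the first end groups charged.

The data come from a simulation from invented constants; noise was put on by code.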